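41% of the charge as open intermediate at 3.00 min is the highest reading of the teal run, and the flask repeats that recipe at a lower concentration.

| flask | starting material | partner | reagent | remark | time |
|---|---|---|---|---|---|
| teal | 0.40 M | 1.2 equiv | 1 equiv | run made earlier |  |
| flask | 0.20 M | 1.20 equiv | 1.00 equiv |  | 80 min |

teal run (percent of the starting material charged)

| time / min | open intermediate / % | target / % |
|---|---|---|
| 0.667 | 20 | 1 |
| 1.00 | 32 | 4 |
| 2.00 | 37 | 0 |
| 3.00 | 41 | 0 |
| 5.00 | 36 | 2 |
| 8.00 | 28 | 0 |

(standard deviation of a reading: 2 percentage points)

- time, not beyond 80 min, at which the flask holds most open intermediate
- the amount of open intermediate, in percent of the starting material charged, at that time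

- the numbers in the tables scatter with a standard deviation of 2 percentage points

Read downward, the rows up to 3.00 min are the rise, and their plain mean, 32.5%, stands in for the curve. The rows after it are the fall, to 28% at 8.00 min, a net rate of 0.0763 /min, while the target column stays at or under 4%.

The reckoning here lets that rate act as a first-order drain on the mean throughout the rise, which gives 0.181 as the amount drained by the peak per amount standing at the peak, the drain ratio. On this reckoning the teal run has made a fraction of about 48.4% by its highest reading.

If formation is bimolecular, then at fixed equivalents the rise lengthens as the concentration falls, so the flask should peak near 6.00 min with a ratio of 0.363, and the same made fraction leaves 35.5%. Weighting the rows by time gives a mean of 29.6%, which shifts that peak by 0.36 points against a scatter of 2 points.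

The forecast, holding that “Halving the concentration should roughly halve the bimolecular formation rate.”, gives 30% at 5 min, which is lower and earlier than this reckoning.

The flask peaks at 4.34 min with 33.3%, earlier than either estimate, and the forecast's height stands within its margin. At that time the flask holds 14.1% of decomposed reagent and 0.595% of target, so its drain ratio is 0.440 against the 0.363 reckoned.

    starting material + reagent → open intermediate (k = 1.30 /M/min)
    reagent + partner → second intermediate (k = 0.340 /M/min)
    open intermediate + second intermediate → target (k = 0.480 /M/min)
    2 second intermediate → homo product (k = 0.160 /M/min)
    open intermediate → decomposed reagent (k = 0.130 /min)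
    second intermediate → side product (k = 0.570 /min)

A neighbour flask with 0.12 M of starting material, at the same equivalents and time, has a reckoned drain ratio of 0.605, which leaves a peak of 30.2%; its computed peak is 27.7%.

(Readings and results were computed for an exercise; noise was put on by code.)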